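Readings and results were computed with made-up constants; the scatter is artificial.

Every G you charged stays counted: G, E and J as read, plus whatever the readings do not show, add up to the whole charge. In amber at 5.00 min the unseen part is 79.5 %. So watch the selectivity, the share of E in E plus J, which amber reads as 80.6 % at 1.33 min and 58.5 % at 5.00 min.

| flask | G | D | X | remark | time |
|---|---|---|---|---|---|
| amber | 0.050 M | 1.1 equiv | 2 equiv | run made earlier |  |
| red | 0.050 M | 1.5 equiv | 2 equiv | run made earlier |  |
| teal | 0.050 M | 2.4 equiv | 2 equiv | run made earlier |  |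
| green | 0.025 M | 1.1 equiv | 2 equiv | run made earlier |  |
| oak | 0.050 M (fed, over 6.0 min) | 1.10 equiv | 2.00 equiv | all else is in the flask from the start; the feed brings no volume worth counting | 8.0 min |
| birch | 0.050 M | 1.10 equiv | 2.00 equiv (fed, over 6.0 min) | all else is in the flask from the start; the feed brings no volume worth counting | 8.0 min |
| maple | 0.050 M | 1.10 equiv | 2.00 equiv | everything together at the start | 8.0 min |

| run | time / min | E / % | J / % | G / % |
|---|---|---|---|---|
| amber | 0.417 | 14.8 | 1.1 | 33.0 |
| amber | 0.667 | 15.8 | 2.2 | 23.8 |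
| amber | 1.33 | 15.4 | 3.7 | 14.8 |
| amber | 2.50 | 12.1 | 3.9 | 10.5 |
| amber | 5.00 | 7.6 | 5.4 | 7.5 |
| red | 2.00 | 18.0 | 5.1 | 11.2 |
| red | 4.00 | 13.2 | 6.3 | 7.7 |
| red | 6.00 | 10.7 | 7.5 | 6.5 |
| red | 8.00 | 7.7 | 7.9 | 4.4 |
| red | 10.0 | 6.4 | 8.5 | 3.5 |
| teal | 0.833 | 30.5 | 3.2 | 15.0 |
| teal | 2.50 | 26.4 | 7.4 | 10.3 |
| teal | 4.00 | 21.9 | 9.6 | 7.5 |
| teal | 6.00 | 17.5 | 10.5 | 6.6 |
| teal | 10.0 | 12.8 | 12.8 | 5.0 |
| green | 2.00 | 12.8 | 2.3 | 19.7 |
| green | 4.00 | 9.8 | 3.0 | 12.9 |
| green | 6.00 | 7.8 | 4.1 | 10.0 |
| green | 8.00 | 6.2 | 4.2 | 7.9 |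
| green | 10.0 | 4.9 | 4.5 | 7.4 |

(scatter of a reading: 0.5 percentage points)

- a species is counted by the G in it: one J counts as two

1. the flask that comes out highest in share of E in E plus J, or "all alike" when all lie within 1.5 percentage points (oak / birch / maple / all alike)
2. share of E in E plus J at the end, oak
3. share of E in E plus J at the end, birch
4. share of E in E plus J at the end, maple

You take over three flasks, each stopping at 8.0 min. The number to carry is the mean age of G (a mean residence time): end time less half the feed time, 5.00 min in oak. A flask with G all in at the start is the zero of this scale, its age equal to its clock, so maple and birch stand at 8.0 min and amber, charged as maple, serves as the calibration. Oak's age matches amber's last reading, so I expect oak near 58.5 %. Amber stops there. Red, with more D, reads 49.4 % at 8.00 min, and it reached 58.8 % only at 6.00 min, later than amber, so I put maple and birch a little under 49.4 %. Leave oak's feed alone: a quicker feed raises the age.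

The forecast also picks oak, since “slow G feed keeps G low”, with oak 56 % (50 % to 63 %), lower than mine, and birch and maple 49 % each.

The flasks give oak 58.6 %, birch 45.8 % and maple 47.2 %, so oak leads.

    G + D ⇌ E (K = 40.0 L mol⁻¹, k = 0.330 L mol⁻¹ s⁻¹)
    X + D ⇌ L (K = 18.0 L mol⁻¹, k = 0.370 L mol⁻¹ s⁻¹)
    2 G → Z (k = 0.620 L mol⁻¹ s⁻¹)
    G + E → J (k = 0.100 L mol⁻¹ s⁻¹)

Among the steps tried, the return of E to G + D is the largest single effect on the gap between oak and birch: the gap of 13 percentage points in oak's favour becomes −12 points in the run with that return taken away. Within oak, feed time moves age and selectivity together: the same flask with the feed over 0.600 min has its age raised from 5.00 min to 7.70 min, and its selectivity at the end drops from 58.6 % to 47.5 %.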